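**Strategy**

Numbering (germacranolide): C1 ketone, C4=C5 (Z)-alkene, C6 lactone carbinol, C7=C11 butenolide alkene, C12 lactone carbonyl, C8 acetoxy carbon, C10=C14 methylene. The route rests on the C5–C6 disconnection: C6 is both the γ-carbon of the butenolide and allylic to the cis ring alkene, so a (Z)-vinyl nucleophile at C5 can add to a C6 aldehyde. One intramolecular Nozaki–Hiyama–Kishi coupling closes the ten-membered carbocycle, sets C6 under control of C8, and the alkoxide then closes the butenolide onto the cis C12 ester. The precursor is an acyclic (Z)-vinyl iodide carrying a (Z)-β-formyl acrylate, unmasked from a 2-silylfuran by singlet oxygen.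

Key step: step 12

Assumption: tributyl(2-bromoallyl)stannane 12 is taken as purchasable (otherwise one step from 2,3-dibromopropene); in step 7 the controller antipode is the one that the reagent's chair model assigns to Si-face addition, and (S,S) is written.

**Route**

Step 1
Reactants: 1 prop-2-yn-1-ol
Product: 3 (2Z)-3-iodo-2-methylprop-2-en-1-ol, via magnesium chelate 2 (not isolated)
Conditions: MeMgBr (2.5 equiv), CuI (copper monoiodide, 10 mol %), THF, −10 °C → rt; then I2, −78 → 0 °C
Reagents that add atoms: methylmagnesium bromide (C[Mg]Br); iodine (II)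
Why: Copper-catalysed anti-carbomagnesiation of the propargylic alkoxide puts methyl on the internal carbon and magnesium on the terminal carbon inside a five-membered chelate, so iodinolysis with retention should give the iodide cis to the CH2OH arm, which is the (Z)-geometry needed at C4=C5.

Step 2
Reactants: 3 (2Z)-3-iodo-2-methylprop-2-en-1-ol
Product: 4 (1Z)-3-bromo-1-iodo-2-methylprop-1-ene
Conditions: CBr4, PPh3, CH2Cl2, 0 °C
Reagents that add atoms: carbon tetrabromide (BrC(Br)(Br)Br)
Why: The Appel reaction should convert the primary allylic alcohol into the bromide under neutral conditions without touching the vinyl iodide or the alkene geometry.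

Step 3
Reactants: 4 (1Z)-3-bromo-1-iodo-2-methylprop-1-ene; 5 N-methoxy-N-methylacetamide
Product: 6 (4Z)-5-iodo-N-methoxy-N,4-dimethylpent-4-enamide
Conditions: LiN(i-Pr)2 (1.05 equiv), THF, −78 °C; then 4, −78 → −30 °C
Reagents that add atoms: none
Why: SN2 alkylation of the lithium enolate of the Weinreb acetamide by the reactive allylic bromide should form C2–C3, and an amide enolate does not exchange with the vinyl iodide.

Step 4
Reactants: 7 furan-3-ylmethanol
Product: 9 {2-[tert-butyl(dimethyl)silyl]furan-3-yl}methanol, via silyl ether 8 (not isolated)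
Conditions: n-BuLi (1.05 equiv), THF, −78 °C; TBSCl (1.0 equiv), → rt; then n-BuLi (1.2 equiv), HMPA, −78 °C → rt; aq. NH4Cl
Reagents that add atoms: tert-butyl(chloro)dimethylsilane (C[Si](C)(Cl)C(C)(C)C)
Why: O-Silylation followed by α-lithiation next to the silyloxymethyl arm and a 1,4 O→C silyl shift (retro-Brook rearrangement) should move silicon onto the furan carbon that is to become C12.

Step 5
Reactants: 9 {2-[tert-butyl(dimethyl)silyl]furan-3-yl}methanol
Product: 10 5-[tert-butyl(dimethyl)silyl]-4-(hydroxymethyl)furan-3-carbaldehyde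
Conditions: n-BuLi (2.2 equiv), DME, 0 °C; DMF, −78 °C → rt; aq. NH4Cl
Reagents that add atoms: N,N-dimethylformamide (CN(C)C=O)
Why: In this directed ortho-metalation the silyl group blocks the neighbouring α-position, so the lithium alkoxide should steer the second lithiation to the adjacent β-carbon (future C7), and formylation of the dianion installs the future C8 aldehyde.

Step 6
Reactants: 10 5-[tert-butyl(dimethyl)silyl]-4-(hydroxymethyl)furan-3-carbaldehyde
Product: 11 5-[tert-butyl(dimethyl)silyl]-4-{[(triethylsilyl)oxy]methyl}furan-3-carbaldehyde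
Conditions: TESCl, imidazole, CH2Cl2, 0 °C
Reagents that add atoms: chlorotriethylsilane (CC[Si](Cl)(CC)CC)
Why: Standard silyl ether formation should mask the C13 hydroxyl as a TES ether that survives the boron and organolithium steps but is lost in dilute acid.

Step 7
Reactants: 11 5-[tert-butyl(dimethyl)silyl]-4-{[(triethylsilyl)oxy]methyl}furan-3-carbaldehyde; 12 tributyl(2-bromoprop-2-en-1-yl)stannane
Product: 13 (1S)-3-bromo-1-(5-[tert-butyl(dimethyl)silyl]-4-{[(triethylsilyl)oxy]methyl}furan-3-yl)but-3-en-1-ol
Conditions: (4S,5S)-2-bromo-4,5-diphenyl-1,3-bis(p-tolylsulfonyl)-1,3,2-diazaborolidine (1.1 equiv), 12, CH2Cl2, rt; then 11, −78 °C; pH 7 buffer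
Reagents that add atoms: none
Why: Tin-to-boron transmetalation should give a chiral B-(2-bromoallyl)diazaborolidine that adds to the aldehyde through a closed chair transition state (reagent-controlled enantioselective allylboration), the controller fixing Si-face attack and hence (S) at C8.

Step 8
Reactants: 13 (1S)-3-bromo-1-(5-[tert-butyl(dimethyl)silyl]-4-{[(triethylsilyl)oxy]methyl}furan-3-yl)but-3-en-1-ol; 6 (4Z)-5-iodo-N-methoxy-N,4-dimethylpent-4-enamide
Product: 16 (1S,7Z)-1-{5-[tert-butyl(dimethyl)silyl]-4-(hydroxymethyl)furan-3-yl}-1-hydroxy-8-iodo-7-methyl-3-methylideneoct-7-en-4-one, via alkenylmagnesium alkoxide 14 (not isolated), via TES-protected hydroxy enone 15 (not isolated)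
Conditions: t-BuLi (3.05 equiv), Et2O, −78 °C; MgBr2·OEt2 (1.2 equiv), −78 °C; 6, −78 → 0 °C; then 1 M HCl, THF, 0 °C → rt
Reagents that add atoms: none
Why: Bromine–lithium exchange, transmetalation to magnesium (to suppress iodine–metal exchange with 6) and acylation by the Weinreb amide (Weinreb ketone synthesis, no over-addition) should form C1–C10 directly at the enone level, and the acidic quench also removes the primary TES ether.

Step 9
Reactants: 16 (1S,7Z)-1-{5-[tert-butyl(dimethyl)silyl]-4-(hydroxymethyl)furan-3-yl}-1-hydroxy-8-iodo-7-methyl-3-methylideneoct-7-en-4-one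
Product: 17 (1S,7Z)-1-{4-[(acetyloxy)methyl]-5-[tert-butyl(dimethyl)silyl]furan-3-yl}-8-iodo-7-methyl-3-methylidene-4-oxooct-7-en-1-yl acetate
Conditions: Ac2O, pyridine, DMAP (cat.), CH2Cl2, 0 °C → rt
Reagents that add atoms: acetic anhydride (CC(=O)OC(C)=O)
Why: DMAP-catalysed acylation should esterify both free hydroxyls and so install both acetates of the target in one operation without affecting C8.

Step 10
Reactants: 17 (1S,7Z)-1-{4-[(acetyloxy)methyl]-5-[tert-butyl(dimethyl)silyl]furan-3-yl}-8-iodo-7-methyl-3-methylidene-4-oxooct-7-en-1-yl acetate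
Product: 20 (1S,7Z)-1-{4-[(acetyloxy)methyl]-2-hydroxy-5-oxo-2,5-dihydrofuran-3-yl}-8-iodo-7-methyl-3-methylidene-4-oxooct-7-en-1-yl acetate (both lactol epimers), via furan endoperoxide 18 (not isolated), via silyl ester 19 (not isolated)
Conditions: O2, tetraphenylporphyrin (cat.), visible light, CH2Cl2, −78 °C; then warm, H2O
Reagents that add atoms: dioxygen (O=O)
Why: Singlet oxygen should add [4+2] to the electron-rich furan much faster than to the deactivated alkenes, and in the endoperoxide the silyl group shifts from carbon to peroxide oxygen (silyl-directed furan photooxygenation), so only C12 becomes the carboxyl carbon and hydrolysis of the silyl ester leaves C6 at the aldehyde level as the γ-hydroxybutenolide.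

Step 11
Reactants: 20 (1S,7Z)-1-{4-[(acetyloxy)methyl]-2-hydroxy-5-oxo-2,5-dihydrofuran-3-yl}-8-iodo-7-methyl-3-methylidene-4-oxooct-7-en-1-yl acetate
Product: 21 methyl (2Z,4S,10Z)-4-(acetyloxy)-2-[(acetyloxy)methyl]-3-formyl-11-iodo-10-methyl-6-methylidene-7-oxoundeca-2,10-dienoate
Conditions: MeI, K2CO3, DMF, 0 °C
Reagents that add atoms: iodomethane (CI)
Why: Under mild base the lactol is in equilibrium with its ring-opened (Z)-formyl carboxylate, whose SN2 O-methylation should free the C6 aldehyde while the tetrasubstituted C7=C11 bond keeps CHO and CO2Me cis.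

Step 12
Reactants: 21 methyl (2Z,4S,10Z)-4-(acetyloxy)-2-[(acetyloxy)methyl]-3-formyl-11-iodo-10-methyl-6-methylidene-7-oxoundeca-2,10-dienoate
Product: 23 (6R,8S)-8,13-diacetoxy-1-oxogermacra-4(Z),7(11),10(14)-trien-12,6-olide, via macrocyclic hydroxy ester 22 (not isolated)
Conditions: CrCl2 (10 equiv), NiCl2 (0.1 equiv), degassed DMSO/THF, rt, 21 added by syringe pump to about 0.002 M; aqueous sodium serinate work-up (a trace of p-TsOH in CH2Cl2 if lactonisation is incomplete)
Reagents that add atoms: none
Why: NiCl2 is reduced by CrCl2 to zerovalent nickel, which inserts into the C5–I bond with retention of the (Z)-geometry and passes the alkenyl group to trivalent chromium; the alkenylchromium adds to the C6 aldehyde and the chromium alkoxide of 22 then attacks the cis C12 methyl ester with loss of methoxide. The closest known reaction type is the intramolecular Nozaki–Hiyama–Kishi coupling used for medium and large carbocycles, here a reductive union of two electrophilic carbons made possible by polarity reversal at C5. The ten-membered carbocycle closes by a 10-exo-trig addition to the formyl group, and the butenolide by a 5-exo-trig acyl substitution enforced by the (Z)-C7=C11 bond. C6 is the only new stereocenter and is controlled by C8: allylic 1,3-strain with the C13 methylene should hold the C8–H bond in the plane of C7=C11, which places the C9 arm on one face, and the short tether can deliver C5 only to that face of the s-trans formyl group, which corresponds to (6R). The step needs aldehyde-over-ketone chemoselectivity, which organochromium reagents provide, and ring closure over oligomerisation, which slow addition at high dilution, the cis C4=C5 bond and the sp2 centers C1, C7 and C10 should favour.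

**Compound list**

1 | prop-2-yn-1-ol | C#CCO | starting material
2 | 4-methyl-2,5-dihydro-1,2-oxamagnesole (cyclic alkenylmagnesium alkoxide) | CC1=C[Mg]OC1 | intermediate (not isolated)
3 | (2Z)-3-iodo-2-methylprop-2-en-1-ol | OC/C(C)=C\I | intermediate
4 | (1Z)-3-bromo-1-iodo-2-methylprop-1-ene | BrC/C(C)=C\I | intermediate
5 | N-methoxy-N-methylacetamide | CC(=O)N(C)OC | starting material
6 | (4Z)-5-iodo-N-methoxy-N,4-dimethylpent-4-enamide | CON(C)C(=O)CC/C(C)=C\I | intermediate
7 | furan-3-ylmethanol | OCc1ccoc1 | starting material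
8 | tert-butyl(furan-3-ylmethoxy)dimethylsilane | CC(C)(C)[Si](C)(C)OCc1ccoc1 | intermediate (not isolated)
9 | {2-[tert-butyl(dimethyl)silyl]furan-3-yl}methanol | OCc1ccoc1[Si](C)(C)C(C)(C)C | intermediate
10 | 5-[tert-butyl(dimethyl)silyl]-4-(hydroxymethyl)furan-3-carbaldehyde | O=Cc1coc([Si](C)(C)C(C)(C)C)c1CO | intermediate
11 | 5-[tert-butyl(dimethyl)silyl]-4-{[(triethylsilyl)oxy]methyl}furan-3-carbaldehyde | O=Cc1coc([Si](C)(C)C(C)(C)C)c1CO[Si](CC)(CC)CC | intermediate
12 | tributyl(2-bromoprop-2-en-1-yl)stannane | C=C(Br)C[Sn](CCCC)(CCCC)CCCC | starting material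
13 | (1S)-3-bromo-1-(5-[tert-butyl(dimethyl)silyl]-4-{[(triethylsilyl)oxy]methyl}furan-3-yl)but-3-en-1-ol | C=C(Br)C[C@H](O)c1coc([Si](C)(C)C(C)(C)C)c1CO[Si](CC)(CC)CC | intermediate
14 | alkenylmagnesium bromide lithium alkoxide from 13 | C=C([Mg]Br)C[C@H](O[Li])c1coc([Si](C)(C)C(C)(C)C)c1CO[Si](CC)(CC)CC | intermediate (not isolated)
15 | (1S,7Z)-1-(5-[tert-butyl(dimethyl)silyl]-4-{[(triethylsilyl)oxy]methyl}furan-3-yl)-1-hydroxy-8-iodo-7-methyl-3-methylideneoct-7-en-4-one | C=C(C[C@H](O)c1coc([Si](C)(C)C(C)(C)C)c1CO[Si](CC)(CC)CC)C(=O)CC/C(C)=C\I | intermediate (not isolated)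
16 | (1S,7Z)-1-{5-[tert-butyl(dimethyl)silyl]-4-(hydroxymethyl)furan-3-yl}-1-hydroxy-8-iodo-7-methyl-3-methylideneoct-7-en-4-one | C=C(C[C@H](O)c1coc([Si](C)(C)C(C)(C)C)c1CO)C(=O)CC/C(C)=C\I | intermediate
17 | (1S,7Z)-1-{4-[(acetyloxy)methyl]-5-[tert-butyl(dimethyl)silyl]furan-3-yl}-8-iodo-7-methyl-3-methylidene-4-oxooct-7-en-1-yl acetate | C=C(C[C@H](OC(C)=O)c1coc([Si](C)(C)C(C)(C)C)c1COC(C)=O)C(=O)CC/C(C)=C\I | intermediate
18 | 2,5-endoperoxide of furan 17 (2,3,7-trioxabicyclo[2.2.1]hept-5-ene, silyl at the C12 bridgehead) | C=C(C[C@H](OC(C)=O)C1=C(COC(C)=O)C2([Si](C)(C)C(C)(C)C)OOC1O2)C(=O)CC/C(C)=C\I | intermediate (not isolated)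
19 | tert-butyl(dimethyl)silyl (2Z,4S,10Z)-4-(acetyloxy)-2-[(acetyloxy)methyl]-3-formyl-11-iodo-10-methyl-6-methylidene-7-oxoundeca-2,10-dienoate | C=C(C[C@H](OC(C)=O)/C(C=O)=C(\COC(C)=O)C(=O)O[Si](C)(C)C(C)(C)C)C(=O)CC/C(C)=C\I | intermediate (not isolated)
20 | (1S,7Z)-1-{4-[(acetyloxy)methyl]-2-hydroxy-5-oxo-2,5-dihydrofuran-3-yl}-8-iodo-7-methyl-3-methylidene-4-oxooct-7-en-1-yl acetate (lactol epimers) | C=C(C[C@H](OC(C)=O)C1=C(COC(C)=O)C(=O)OC1O)C(=O)CC/C(C)=C\I | intermediate
21 | methyl (2Z,4S,10Z)-4-(acetyloxy)-2-[(acetyloxy)methyl]-3-formyl-11-iodo-10-methyl-6-methylidene-7-oxoundeca-2,10-dienoate | C=C(C[C@H](OC(C)=O)/C(C=O)=C(\COC(C)=O)C(=O)OC)C(=O)CC/C(C)=C\I | intermediate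
22 | macrocyclic (6R,8S)-6-hydroxy methyl ester (ten-membered ring closed, lactone still open; present as its chromium alkoxide) | C=C1C[C@H](OC(C)=O)/C(=C(\COC(C)=O)C(=O)OC)[C@H](O)/C=C(/C)CCC1=O | intermediate (not isolated)
23 | (6R,8S)-8,13-diacetoxy-1-oxogermacra-4(Z),7(11),10(14)-trien-12,6-olide | C=C1C[C@H](OC(C)=O)C2=C(COC(C)=O)C(=O)O[C@@H]2/C=C(/C)CCC1=O | target

**Step count**

Total steps: 12. Longest linear sequence: 9 steps (steps 4 to 12, from 7); the side branch is steps 1 to 3, joined at step 8.

**Steps most likely to fail**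

1. Step 12. What may go wrong: electron transfer from divalent chromium to the cross-conjugated α-methylene ketone (reduction or reductive coupling), intermolecular coupling outrunning the slow ten-membered closure, and, as a second concern, incomplete facial control at C6. Fallback: the ring is closed with C1 at the carbinol level and the ketone is made last. Setting out from 17, NaBH4/CeCl3·7H2O in MeOH at −78 °C (Luche reduction) should reduce only the enone carbonyl and give the allylic alcohol F1 (epimers at C1). Singlet-oxygen unmasking as in step 10 should give the hydroxybutenolide F2, and MeI/K2CO3 the formyl ester F3. The same CrCl2/NiCl2 closure, now free of the enone, should give the macrocyclic hydroxy lactone F4. Dess–Martin oxidation of the allylic C1 carbinol comes back to the route at 23.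

2. Step 8. What may go wrong: iodine–metal exchange between the alkenyl organometallic and the vinyl iodide of 6, proton transfer from the furan α-position to the alkenyl anion, or enolisation of the amide, each eroding the acylation. Fallback: the iodide is introduced only after the organometallic step. Setting out from 13, the same bromine–lithium exchange quenched with the iodine-free amide 5 (neutral work-up) should give the methyl enone F5. Double deprotonation with LiN(i-Pr)2 (alkoxide and kinetic α'-enolate, THF/DMPU, −78 °C) and C-alkylation with bromide 4 should form C2–C3 and deliver 15. After the same dilute-acid desilylation this comes back to the route at 16.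

3. Step 7. What may go wrong: insufficient or wrongly assigned facial selectivity in the allyl transfer to the ortho-disubstituted heteroaryl aldehyde. Fallback: C8 is set by ketone reduction with a model of known sense. Setting out from 11, a racemic Nozaki–Hiyama allylation with 2,3-dibromopropene and CrCl2 (no nickel, THF) should give the racemic carbinol F6. Dess–Martin oxidation should give the aryl ketone F7. Corey–Bakshi–Shibata reduction with the (R)-2-methyl-oxazaborolidine and BH3·SMe2, for which the aryl-large/alkyl-small model predicts the (S)-alcohol, comes back to the route at 13.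

**Further compounds**

F1 | step 12 | (1S,7Z)-1-{4-[(acetyloxy)methyl]-5-[tert-butyl(dimethyl)silyl]furan-3-yl}-4-hydroxy-8-iodo-7-methyl-3-methylideneoct-7-en-1-yl acetate (C4 epimers) | C=C(C[C@H](OC(C)=O)c1coc([Si](C)(C)C(C)(C)C)c1COC(C)=O)C(O)CC/C(C)=C\I
F2 | step 12 | (1S,7Z)-1-{4-[(acetyloxy)methyl]-2-hydroxy-5-oxo-2,5-dihydrofuran-3-yl}-4-hydroxy-8-iodo-7-methyl-3-methylideneoct-7-en-1-yl acetate | C=C(C[C@H](OC(C)=O)C1=C(COC(C)=O)C(=O)OC1O)C(O)CC/C(C)=C\I
F3 | step 12 | methyl (2Z,4S,10Z)-4-(acetyloxy)-2-[(acetyloxy)methyl]-3-formyl-7-hydroxy-11-iodo-10-methyl-6-methylideneundeca-2,10-dienoate | C=C(C[C@H](OC(C)=O)/C(C=O)=C(\COC(C)=O)C(=O)OC)C(O)CC/C(C)=C\I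
F4 | step 12 | (6R,8S)-8,13-diacetoxy-1-hydroxygermacra-4(Z),7(11),10(14)-trien-12,6-olide (C1 epimers) | C=C1C[C@H](OC(C)=O)C2=C(COC(C)=O)C(=O)O[C@@H]2/C=C(/C)CCC1O
F5 | step 8 | (5S)-5-(5-[tert-butyl(dimethyl)silyl]-4-{[(triethylsilyl)oxy]methyl}furan-3-yl)-5-hydroxy-3-methylidenepentan-2-one | C=C(C[C@H](O)c1coc([Si](C)(C)C(C)(C)C)c1CO[Si](CC)(CC)CC)C(C)=O
F6 | step 7 | racemic 3-bromo-1-(5-[tert-butyl(dimethyl)silyl]-4-{[(triethylsilyl)oxy]methyl}furan-3-yl)but-3-en-1-ol | C=C(Br)CC(O)c1coc([Si](C)(C)C(C)(C)C)c1CO[Si](CC)(CC)CC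
F7 | step 7 | 3-bromo-1-(5-[tert-butyl(dimethyl)silyl]-4-{[(triethylsilyl)oxy]methyl}furan-3-yl)but-3-en-1-one | C=C(Br)CC(=O)c1coc([Si](C)(C)C(C)(C)C)c1CO[Si](CC)(CC)CC
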